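The starting complex gives up leaving ligand to incoming ligand one exchange at a time, and you must say which form leads at the end of each flask, and by how much.

common to all: starting complex 0.20 M; leaving ligand 0.400 M; time 12 h

| run | incoming ligand |
|---|---|
| Thursday's | 0.190 M |
| Wednesday's | 0.380 M |
| Sunday's | 0.760 M |

    starting complex + incoming ligand → leaving ligand + complex with one exchanged (k1 = 2.2 × 10⁻⁴ M⁻¹ s⁻¹)
    complex with one exchanged + incoming ligand → leaving ligand + complex with two exchanged (k2 = 8.2 × 10⁻⁵ M⁻¹ s⁻¹)
    complex with two exchanged + incoming ligand → leaving ligand + complex with three exchanged (k3 = 1.1 × 10⁻⁴ M⁻¹ s⁻¹)
    starting complex + complex with two exchanged ⇌ idle adduct, settled at all times (K4 = 26 M⁻¹)

- percentages count the starting complex that a species holds: one idle adduct counts as two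
- complex with two exchanged is meant together with its idle adduct
- in an amount of complex with two exchanged, one idle adduct counts as one complex with two exchanged
- run time (Thursday's): 12 h

1. which of these there is most of at the end, counted by the starting complex in it, Thursday's (complex with two exchanged / complex with one exchanged / complex with three exchanged / starting complex)
2. which of these there is most of at the end, counted by the starting complex in it, Wednesday's (complex with two exchanged / complex with one exchanged / complex with three exchanged / starting complex)
3. which of these there is most of at the end, counted by the starting complex in it, Sunday's (complex with two exchanged / complex with one exchanged / complex with three exchanged / starting complex)
4. final amount of the leader among these, as a percentage of the starting complex charged, in Thursday's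
5. final amount of the leader among these, as a percentage of the starting complex charged, in Wednesday's
6. final amount of the leader among these, as a percentage of the starting complex charged, in Sunday's

Climb the ladder from the fastest rung. The adduct balance takes no time, and the equilibrium constant times c(starting complex) stands at 5.2 at the start of Thursday's, above one, so early complex with two exchanged is more bound than free. Next comes the first exchange, with a half-life of 4.6 h at Thursday's charge. It is quicker than the third exchange at 9.2 h and the second at 12 h, so it runs ahead of them.

Each exchange carries the incoming ligand to the first power and the balance has no clock, so composition should follow the ligand's concentration summed over time, not time itself. My correction is simple: the first exchange soon eats about c(starting complex) of ligand, so subtract that from the charge. The working dose is the rate constant of the first exchange, times charged c(incoming ligand) minus charged c(starting complex), times time. For Wednesday's it is 1.71, and for Sunday's 5.32.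

The first two exchanges alone, adduct ignored, put the peak of complex with one exchanged at a dose of 1.57. So I expect complex with one exchanged to lead Wednesday's, whose dose stands just past that peak, while Sunday's stands further on. In Thursday's the charge is 0.950 ligand per complex, which makes the ligand the limiting reagent of the first exchange, so the dose counts nothing there and I simply expect complex with one exchanged to lead. My reckoning stops short of percentages, and it can't separate the two- and three-exchanged complexes in Sunday's.

The forecast names complex with one exchanged at 48% for Thursday's, complex with one exchanged at 48% for Wednesday's and complex with three exchanged at 38% for Sunday's, on the ground that “all three runs follow one composition path and differ only in where they stop”.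

The simulation gives complex with one exchanged at 48.1%, complex with one exchanged at 48.5% and complex with three exchanged at 38.5%, so the forecast stands. Sunday's complex with three exchanged has moved 6 points, which lies past either end of the forecast's range of 34% to 42%, at 0.696 M or 0.825 M of incoming ligand. Now read Wednesday's flask at 20 h: scaling 1.71 by time gives a dose of 2.85, against 2.66 for Sunday's at 6.00 h, so the two should look alike. Sunday's then holds 6.27% starting complex and 13.1% complex with three exchanged; the neighbour holds 6.05% and 13.8%.

All constants are made up; the flask was simulated.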